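## Retrosynthesis
1. Target (**10**) ⇐ CAN oxidation of the bis-naphthalenetriol **9** ⇐ protodestannylation and MOM removal of **8**.
2. **8** ⇐ bidirectional thermal benzannulation (Moore/Liebeskind 4π-opening, 6π-closure) of the bis(4-aryl-4-hydroxycyclobutenone) **7**. This builds both quinone rings at once and fixes the peri oxygen and the 3-OEt regiochemistry.
3. **7** ⇐ bis-ortho-lithiation of the bis-MOM biaryl **3** and double addition to 3-ethoxy-4-(tributylstannyl)cyclobutenedione **6** (from diethyl squarate).
4. The hindered biaryl bond is already present in the commercial diol **1**, so no late biaryl coupling is used. Ring order: biaryl (pre-formed), then the two cyclobutenones, then the two six-membered quinone rings.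

**Assumptions**
- The target has no stereocentres, and its SMILES gives no axis descriptor. I make it as the unresolved (racemic or rapidly equilibrating) tetra-ortho-substituted biaryl and do not try to control the axis.
- 6,6'-Dimethylbiphenyl-2,2'-diol (**1**) is treated as commercially available.
- "3-Ethoxy" uses juglone numbering: OEt sits next to the C4=O that is peri to the 5-OH.

## Route

**Step 1**
Reactants: **1** 6,6'-dimethylbiphenyl-2,2'-diol; **2** chloromethyl methyl ether
Product: **3** 2,2'-bis(methoxymethoxy)-6,6'-dimethylbiphenyl
Conditions: NaH (2.5 equiv), MOMCl (2.4 equiv), THF/DMF, 0 °C → rt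
Reagents that add atoms: MOMCl, ClCOC
Why: Double Williamson-type O-alkylation gives strong ortho-directing MOM ethers; no stereocentre is formed.

**Step 2**
Reactants: **4** diethyl squarate; **5** tributylstannane (as Bu3SnLi)
Product: **6** 3-ethoxy-4-(tributylstannyl)cyclobut-3-ene-1,2-dione
Conditions: Bu3SnH, LDA, THF, −78 → 0 °C to make Bu3SnLi; then **4**, −78 °C; aq NH4Cl
Reagents that add atoms: Bu3SnH, CCCC[SnH](CCCC)CCCC
Why: Bu3Sn⁻ displaces one ethoxide of the vinylogous ester by addition–elimination (SNV). This puts the single remaining OEt next to the more electrophilic carbonyl and leaves the future C2 carbon as a C–Sn "masked H".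

**Step 3**
Reactants: **3**; **6** (2.5 equiv)
Product: **7** bis[4-aryl-4-hydroxy-3-ethoxy-2-(tributylstannyl)cyclobut-2-en-1-one] (diastereomer mixture)
Conditions: n-BuLi (2.2 equiv), TMEDA, Et2O, 0 °C → rt, 3 h; then **6**, THF, −78 → −40 °C; aq NH4Cl
Reagents that add atoms: none beyond **6** itself (n-BuLi and NH4Cl leave only H)
Why: Directed ortho-metalation at C3/C3' (the BINOL-MOM type 3,3'-dilithiation) followed by 1,2-addition of ArLi to the non-vinylogous-ester carbonyl of **6**. Two quaternary carbinol stereocentres form as a mixture, and both are destroyed in Step 4. Proposed new method: bidirectional addition of a dilithiated tetra-ortho-substituted biaryl to a 4-stannylcyclobutenedione; mechanism as above, closest known reactions are ArLi additions to 4-stannyl-/dialkoxycyclobutenediones and BINOL-MOM 3,3'-dilithiation.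

**Step 4**
Reactant: **7**
Product: **8** bis(1,4-dihydroxy-3-ethoxy-2-stannyl-5-MOMO-naphthalene) biaryl
Conditions: p-xylene, 140 °C, 3 h, sealed under Ar
Reagents that add atoms: none
Why: Moore rearrangement. Thermal 4π ring-opening gives an aryl-vinylketene, and 6π-electrocyclisation onto the only free ortho carbon (C4; the other ortho carbon carries OMOM) gives the 1,4-naphthalenediol. This sets C4–OH peri to the C5-OMOM and C3–OEt next to it. Proposed new method: bidirectional double Moore cascade on a hindered biaryl; the closest known reaction is the Liebeskind–Moore quinone synthesis from 4-aryl-4-hydroxycyclobutenones.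

**Step 5**
Reactant: **8**
Product: **9** bis(3-ethoxynaphthalene-1,4,5-triol) biaryl
Conditions: TFA/CH2Cl2 (1:4), 0 °C → rt, 2 h, Ar
Reagents that add atoms: none (TFA and water leave only H)
Why: The electron-rich arylstannane undergoes ipso-protonation (protodestannylation), installing C2–H. The same acid cleaves the MOM acetals to the phenols.

**Step 6**
Reactant: **9**
Product: **10** 3,3'-diethoxyisodiospyrin (target)
Conditions: CAN (4.5 equiv), MeCN/H2O 4:1, 0 °C, 10 min
Reagents that add atoms: none
Why: Ce(IV) oxidises each 1,4-naphthalenediol to the 1,4-quinone. The peri-OH (chelated) and the vinylogous ethyl ether survive, and no stereocentre is created.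

## Compound list
1 | 6,6'-dimethylbiphenyl-2,2'-diol | Cc1cccc(O)c1-c1c(C)cccc1O | starting material
2 | chloromethyl methyl ether | ClCOC | starting material
3 | 2,2'-bis(MOM-oxy)-6,6'-dimethylbiphenyl | COCOc1cccc(C)c1-c1c(C)cccc1OCOC | intermediate
4 | diethyl squarate | CCOC1=C(OCC)C(=O)C1=O | starting material
5 | tributylstannane | CCCC[SnH](CCCC)CCCC | starting material
6 | 3-ethoxy-4-(tributylstannyl)cyclobut-3-ene-1,2-dione | CCOC1=C([Sn](CCCC)(CCCC)CCCC)C(=O)C1=O | intermediate
7 | bis-cyclobutenone (stereocentres undefined, diastereomer mixture) | COCOc1c(C2(O)C(OCC)=C([Sn](CCCC)(CCCC)CCCC)C2=O)ccc(C)c1-c1c(C)ccc(C2(O)C(OCC)=C([Sn](CCCC)(CCCC)CCCC)C2=O)c1OCOC | intermediate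
8 | bis(stannyl-naphthalenediol), bis-MOM | Oc1c([Sn](CCCC)(CCCC)CCCC)c(OCC)c(O)c2c(OCOC)c(-c3c(C)cc4c(c3OCOC)c(O)c(OCC)c([Sn](CCCC)(CCCC)CCCC)c4O)c(C)cc12 | intermediate
9 | bis(3-ethoxynaphthalene-1,4,5-triol) | Oc1cc(OCC)c(O)c2c(O)c(-c3c(C)cc4c(O)cc(OCC)c(O)c4c3O)c(C)cc12 | intermediate
10 | 3,3'-diethoxyisodiospyrin | CCOC1=CC(=O)c2cc(C)c(-c3c(C)cc(O)c4c3C(=O)C=C(OCC)C4=O)c(O)c2C1=O | target

## Totals
- Total steps: 6, including reagent preparation in Step 2.
- Longest linear sequence: 5 steps (1, 3, 4, 5, 6).

## Three steps most likely to fail
1. **Step 3.** Tin–lithium exchange, wrong-carbonyl addition, or incomplete bis-addition of the hindered dilithio species.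
   Fallback: drop the squarate strategy and put the biaryl bond last. Make 3-ethoxy-7-methyljuglone by Diels–Alder of 2-ethoxy-1,4-benzoquinone with 1-acetoxy-3-methylbutadiene, then aromatise, and dimerise with Ag2O.
2. **Step 4.** The cascade may stall on the hindered bis-substrate (mono-cyclisation, or the ketene trapped by OH or OMOM), and the 6π closure may be poor.
   Fallback: run the same Moore–Liebeskind sequence on a monomeric 6-bromo aryl to give a 6-bromo-3-ethoxy-5-MOMO-7-methylnaphthoquinone. Then form the biaryl bond last by Ni(0)/Zn reductive homocoupling or Miyaura borylation/Suzuki, followed by MOM removal.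
3. **Step 5.** The leuco-triol may over-oxidise or lose the vinylogous ethyl ether under TFA, and protodestannylation may be incomplete.
   Fallback: reorder. Oxidise **8** first (Ag2O) to the bis(stannylquinone), remove Sn by Pd(PPh3)4/HCO2H–Bu3N hydrodestannylation, then remove MOM with ZnBr2/n-PrSH.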